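**Retrosynthetic overview**
1. Last C–C bond: aldol condensation of the aryl methyl ketone with 4-methoxybenzaldehyde gives the chalcone C=C.
2. Last ring: the dihydrofuran C10–O bond is closed by oxidative cycloetherification of a diosphenol.
3. Key fragment union: intermolecular Michael (Friedel–Crafts type) addition of 2',6'-dihydroxy-4'-methoxyacetophenone to aristol-1(10)-ene-8,9-dione forms C1–C5'.
4. The enedione comes from aristolone by C9 oxygenation; the cyclopropane from a sulfonium isopropylide on the cross-conjugated dienone; ring B from a Robinson annulation (Mukaiyama–Michael with methyl vinyl ketone, then aldol) on the silyl enol ether made by asymmetric conjugate methylation of 2-methylcyclohexenone.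
5. Ring order: A (bought) → B → cyclopropane → dihydrofuran.

Assumption: aristolane numbering is used for the terpenoid carbons (ring A = C1–C5, C10; ring B = C5–C10; C11 = cyclopropane CMe2; C14/C15 = methyls on C4/C5), α is the face of C15 and β the face of C11, and primes mark the acetophenone ring (C1' acyl, C5' bonded to C1, O6' bonded to C10).

**Step 1**
Reactants: 1 2-methylcyclohex-2-en-1-one
Product: 3 (R)-trimethyl[(2,3-dimethylcyclohex-1-en-1-yl)oxy]silane, via aluminium enolate 2 (not isolated)
Conditions: Me3Al, Cu(O2CC4H3S) (2 mol %), (R,S,S)-binaphthol/bis(1-phenylethyl)amine phosphoramidite (4 mol %), Et2O, −30 °C; then Me3SiOTf, THF, −30 → 0 °C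
Reagents that add atoms: trimethylaluminium C[Al](C)C; trimethylsilyl trifluoromethanesulfonate C[Si](C)(C)OS(=O)(=O)C(F)(F)F
Why: Copper-catalysed asymmetric conjugate (Michael-type) methyl addition in which the chiral phosphoramidite complex selects the enone face so that C3 becomes R (the ligand antipode is the one chosen to give 3R), and O-silylation of the aluminium enolate fixes the enolate regiochemistry for step 2.

**Step 2**
Reactants: 3 (R)-trimethyl[(2,3-dimethylcyclohex-1-en-1-yl)oxy]silane; 4 but-3-en-2-one (methyl vinyl ketone)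
Product: 5 (2S,3R)-2,3-dimethyl-2-(3-oxobutyl)cyclohexan-1-one
Conditions: BF3·OEt2 (20 mol %), iPrOH (1 equiv), MeNO2, −20 °C
Reagents that add atoms: none
Why: Intermolecular Mukaiyama–Michael addition in which the tetrasubstituted silyl enol ether attacks the activated enone anti to the neighbouring pseudoaxial methyl group, setting the quaternary centre with the two methyls cis, while iPrOH takes up the silyl group.

**Step 3**
Reactants: 5 (2S,3R)-2,3-dimethyl-2-(3-oxobutyl)cyclohexan-1-one
Product: 6 (4aS,5R)-4a,5-dimethyl-4,4a,5,6,7,8-hexahydronaphthalen-2(3H)-one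
Conditions: KOH, MeOH, 65 °C
Reagents that add atoms: none
Why: Intramolecular aldol condensation (second half of the Robinson annulation) closes ring B without touching a stereocentre.

**Step 4**
Reactants: 6 (4aS,5R)-4a,5-dimethyl-4,4a,5,6,7,8-hexahydronaphthalen-2(3H)-one
Product: 9 (4aR,5R)-4a,5-dimethyl-5,6,7,8-tetrahydronaphthalen-2(4aH)-one, via lithium dienolate 7 (not isolated), via silyl dienol ether 8 (not isolated)
Conditions: LiN(iPr)2, THF, −78 °C; Me3SiCl; then Pd(OAc)2, MeCN, rt
Reagents that add atoms: none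
Why: Kinetic α'-deprotonation at C7, O-silylation and Saegusa–Ito oxidation introduce the C6=C7 double bond of the cross-conjugated dienone, and the stereocentres are not involved (the C4a descriptor changes only through CIP priorities).

**Step 5**
Reactants: 9 (4aR,5R)-4a,5-dimethyl-5,6,7,8-tetrahydronaphthalen-2(4aH)-one
Product: 10 aristolone (aristol-9-en-8-one; 1aR,7R,7aR,7bS)
Conditions: iPrSPh2+ BF4−, LiN(iPr)2, DME/CH2Cl2, −78 → −30 °C
Reagents that add atoms: isopropyldiphenylsulfonium tetrafluoroborate CC(C)[S+](c1ccccc1)c1ccccc1.F[B-](F)(F)F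
Why: Corey–Chaykovsky-type gem-dimethylcyclopropanation in which the isopropylide adds to C6 of the disubstituted enone (C10 is fully substituted) from the β face, anti to the axial C15 methyl on C5, and closes onto C7 with loss of Ph2S, setting C6 and C7.

**Step 6**
Reactants: 10 aristolone (aristol-9-en-8-one; 1aR,7R,7aR,7bS)
Product: 12 9-hydroxyaristol-1(10)-en-8-one (C9 epimers), via potassium dienolate 11 (not isolated)
Conditions: KN(SiMe3)2, THF, −78 → −40 °C; 2-(phenylsulfonyl)-3-phenyloxaziridine, −78 °C; AcOH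
Reagents that add atoms: trans-2-(phenylsulfonyl)-3-phenyloxaziridine O=S(=O)(N1OC1c1ccccc1)c1ccccc1
Why: γ-Deprotonation at C1 (the only acidic site, since C7–H is a cyclopropyl hydrogen) gives the extended dienolate, and Davis enolate hydroxylation occurs at the α-carbon C9 with the alkene moving to C1=C10; the C9 configuration is not controlled and is erased in step 7.

**Step 7**
Reactants: 12 9-hydroxyaristol-1(10)-en-8-one (C9 epimers)
Product: 13 aristol-1(10)-ene-8,9-dione
Conditions: Dess–Martin periodinane, NaHCO3, CH2Cl2, 0 °C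
Reagents that add atoms: none
Why: Buffered Dess–Martin oxidation of the secondary α-ketol gives the 1,2-dione and brings C1=C10 into conjugation with C9=O; the product is used at once to limit enolisation toward C2.

**Step 8**
Reactants: 13 aristol-1(10)-ene-8,9-dione; 14 1-(2,6-dihydroxy-4-methoxyphenyl)ethan-1-one
Product: 15 1α-(3-acetyl-2,4-dihydroxy-6-methoxyphenyl)-9-hydroxyaristol-9-en-8-one
Conditions: Sc(OTf)3 (10 mol %), 14 (1.5 equiv), MeCN, −20 → 0 °C
Reagents that add atoms: none
Why: Intermolecular Friedel–Crafts-type Michael addition in which the scandium-chelated alkylidene-1,2-dione is attacked at C1 by the only free (and twofold equivalent) ring carbon of the acylphloroglucinol; antiparallel (axial) attack on the ring A half-chair puts the aryl group on the α face, and C10 is sp2 in the diosphenol product, so C1 is the only centre set.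

**Step 9**
Reactants: 15 1α-(3-acetyl-2,4-dihydroxy-6-methoxyphenyl)-9-hydroxyaristol-9-en-8-one
Product: 16 1'-acetyl-2'-hydroxy-4'-methoxy arene fused through C5'–C1(α) and O6'–C10(α) to aristolane-8,9-dione (cis-fused dihydrobenzofuran)
Conditions: Bu4NI (10 mol %), tBuOOH (2 equiv), EtOAc, rt
Reagents that add atoms: none
Why: Hypoiodite-catalysed oxidative cycloetherification (intramolecular α-aryloxylation at the enol carbon C10 of the diosphenol); the short tether from the α-aryl group allows only a cis-fused dihydrobenzofuran, so the C10–O bond forms on the α face.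

**Step 10**
Reactants: 16 1'-acetyl-2'-hydroxy-4'-methoxy arene fused through C5'–C1(α) and O6'–C10(α) to aristolane-8,9-dione; 17 4-methoxybenzaldehyde
Product: 19 aldol adduct of 16 carrying 3-hydroxy-3-(4-methoxyphenyl)propanoyl at C1' (carbinol epimers), via dilithium phenoxide enolate 18 (not isolated)
Conditions: LiN(SiMe3)2 (2.2 equiv), THF, −78 °C; 17 (1.5 equiv); AcOH, −78 °C
Reagents that add atoms: none
Why: Directed intermolecular aldol addition in which the phenol and the acetyl CH3 are the only acidic sites (the dione is non-enolisable), the enolate is trapped by the aldehyde at low temperature before it can attack the dione, and the new carbinol centre is uncontrolled and removed in step 11.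

**Step 11**
Reactants: 19 aldol adduct of 16 carrying 3-hydroxy-3-(4-methoxyphenyl)propanoyl at C1' (carbinol epimers)
Product: 20 target CNP0121765.1 ((E)-3-(4-methoxyphenyl)prop-2-enoyl at C1')
Conditions: TsOH·H2O (5 mol %), toluene, 40 °C
Reagents that add atoms: none
Why: Acid-catalysed dehydration through the 4-methoxybenzylic cation completes the aldol (Claisen–Schmidt type) condensation and gives the conjugated (E)-enone as the thermodynamic geometry, with the chelated 2'-OH left in place.

**Compound list**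
1 | 2-methylcyclohex-2-en-1-one | CC1=CCCCC1=O | starting material
2 | dimethylaluminium (R)-2,3-dimethylcyclohex-1-en-1-olate | C[C@@H]1CCCC(O[Al](C)C)=C1C | intermediate
3 | (R)-trimethyl[(2,3-dimethylcyclohex-1-en-1-yl)oxy]silane | C[C@@H]1CCCC(O[Si](C)(C)C)=C1C | intermediate
4 | but-3-en-2-one (methyl vinyl ketone) | CC(=O)C=C | starting material
5 | (2S,3R)-2,3-dimethyl-2-(3-oxobutyl)cyclohexan-1-one | CC(=O)CC[C@@]1(C)[C@H](C)CCCC1=O | intermediate
6 | (4aS,5R)-4a,5-dimethyl-4,4a,5,6,7,8-hexahydronaphthalen-2(3H)-one | O=C1C=C2CCC[C@@H](C)[C@]2(C)CC1 | intermediate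
7 | lithium cross-conjugated dienolate of 6 (O8–C8=C7) | [Li]OC1=CC[C@@]2(C)[C@H](C)CCCC2=C1 | intermediate
8 | trimethylsilyl dienol ether of 6 | C[Si](C)(C)OC1=CC[C@@]2(C)[C@H](C)CCCC2=C1 | intermediate
9 | (4aR,5R)-4a,5-dimethyl-5,6,7,8-tetrahydronaphthalen-2(4aH)-one | O=C1C=C2CCC[C@@H](C)[C@]2(C)C=C1 | intermediate
10 | aristolone (aristol-9-en-8-one; 1aR,7R,7aR,7bS; 4α,5α-dimethyl, 6β,7β-cyclopropane) | O=C1C=C2CCC[C@@H](C)[C@]2(C)[C@H]2[C@@H]1C2(C)C | intermediate
11 | potassium dienolate of aristolone (O8–C8=C9–C10=C1) | [K]OC1=CC2=CCC[C@@H](C)[C@]2(C)[C@H]2[C@@H]1C2(C)C | intermediate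
12 | 9-hydroxyaristol-1(10)-en-8-one (C9 epimers, C9 not defined) | O=C1C(O)C2=CCC[C@@H](C)[C@]2(C)[C@H]2[C@@H]1C2(C)C | intermediate
13 | aristol-1(10)-ene-8,9-dione | O=C1C(=O)C2=CCC[C@@H](C)[C@]2(C)[C@H]2[C@@H]1C2(C)C | intermediate
14 | 1-(2,6-dihydroxy-4-methoxyphenyl)ethan-1-one | CC(=O)c1c(O)cc(OC)cc1O | starting material
15 | 1α-(3-acetyl-2,4-dihydroxy-6-methoxyphenyl)-9-hydroxyaristol-9-en-8-one | CC(=O)c1c(O)cc(OC)c(c1O)[C@H]1CC[C@@H](C)[C@]2(C)[C@H]3[C@H](C3(C)C)C(=O)C(O)=C12 | intermediate
16 | 1'-acetyl-2'-hydroxy-4'-methoxy arene fused through C5'–C1(α) and O6'–C10(α) to aristolane-8,9-dione | CC(=O)c1c(O)cc(OC)c2c1O[C@]13C(=O)C(=O)[C@@H]4[C@@H](C4(C)C)[C@@]1(C)[C@H](C)CC[C@H]23 | intermediate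
17 | 4-methoxybenzaldehyde | COc1ccc(C=O)cc1 | starting material
18 | dilithium phenoxide enolate of 16 | [Li]OC(=C)c1c(O[Li])cc(OC)c2c1O[C@]13C(=O)C(=O)[C@@H]4[C@@H](C4(C)C)[C@@]1(C)[C@H](C)CC[C@H]23 | intermediate
19 | aldol adduct: 16 with 3-hydroxy-3-(4-methoxyphenyl)propanoyl in place of acetyl (carbinol not defined) | COc1ccc(C(O)CC(=O)c2c(O)cc(OC)c3c2O[C@]24C(=O)C(=O)[C@@H]5[C@@H](C5(C)C)[C@@]2(C)[C@H](C)CC[C@H]34)cc1 | intermediate
20 | target CNP0121765.1: 16 with (E)-3-(4-methoxyphenyl)prop-2-enoyl in place of acetyl | COc1ccc(/C=C/C(=O)c2c(O)cc(OC)c3c2O[C@]24C(=O)C(=O)[C@@H]5[C@@H](C5(C)C)[C@@]2(C)[C@H](C)CC[C@H]34)cc1 | target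

**Totals**
Total step count: 11. Longest linear sequence: 11 steps (1 → 20); 4, 14 and 17 are bought.

**Three steps most likely to fail**

Step 8, facial selectivity at C1. The arene must enter axially on the α face, syn to the C15 methyl. Attack from the β face, anti to that methyl, may compete or dominate and would give the C1 epimer; 13 can also enolise before it reacts. The fallback sets out from 12 and comes back at 15, and delivers the arene intramolecularly instead. The 9β-epimer 9β-hydroxyaristol-1(10)-en-8-one F1 is separated from 12 (the 9α-epimer is simply oxidised on to 13). Mitsunobu coupling of F1 with 14 (PPh3, DIAD, THF) inverts C9 and gives 9α-(2-acetyl-3-hydroxy-5-methoxyphenoxy)aristol-1(10)-en-8-one F2. Heating F2 (PhNEt2, 150 °C) brings about an aromatic Claisen rearrangement that moves the arene suprafacially from O9 to C1 on the α face and gives 1α-(3-acetyl-2,4-dihydroxy-6-methoxyphenyl)aristol-9-en-8-one F3. Nucleophilic epoxidation of F3 (tBuOOH, DBU) gives the 9,10-epoxy ketone of F3 F4 (drawn as the α-epoxide; either face serves). Base-induced opening of F4 by deprotonation at C9 (KOH, MeOH) gives diosphenol 15.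

Step 9, chemoselectivity of the oxidative closure. The hypoiodite may iodinate the free C3'–H of the electron-rich ring or dehydrogenate C1–C10, and the peroxide may attack the dione. The fallback sets out from 15 and comes back at 16, and closes the ring without an oxidant. Base-mediated (DBU, THF) 5-exo oxa-Michael addition of the O6' phenoxide to C10, the β-carbon of the diosphenol enone, gives the C10–O6' cyclised 9-hydroxy-8-ketone (ketol) F5. Dess–Martin periodinane then oxidises the ketol to the dione 16. Cu(OAc)2 in the same flask is the alternative if the conjugate-addition equilibrium has to be pulled forward.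

Step 10, enolate chemistry beside the electrophilic 1,2-dione. The enolate may add to the dione, or the dione may not survive the base. The fallback sets out from 16 and comes back at 20, and masks the dione as a base-stable protected ketol. NaBH4 (0.3 equiv, MeOH/CH2Cl2, −78 °C) reduces the less hindered C8 carbonyl to give the 8-hydroxy-9-ketone of 16 F6. TBSOTf and 2,6-lutidine silylate both hydroxyls to give the 8-O,2'-O-bis(tert-butyldimethylsilyl) ether of F6 F7. A classical Claisen–Schmidt condensation with 17 (KOH, EtOH, rt) cleaves the aryl silyl ether in the flask and gives the 8-silyloxy-9-keto chalcone F8. Bu4NF/AcOH frees the 8-hydroxy-9-keto chalcone F9, and Dess–Martin oxidation gives 20.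

**Further compounds**
F1 | step 8 | 9β-hydroxyaristol-1(10)-en-8-one | O=C1[C@H](O)C2=CCC[C@@H](C)[C@]2(C)[C@H]2[C@@H]1C2(C)C
F2 | step 8 | 9α-(2-acetyl-3-hydroxy-5-methoxyphenoxy)aristol-1(10)-en-8-one | O=C1[C@@H](Oc3cc(OC)cc(O)c3C(C)=O)C2=CCC[C@@H](C)[C@]2(C)[C@H]2[C@@H]1C2(C)C
F3 | step 8 | 1α-(3-acetyl-2,4-dihydroxy-6-methoxyphenyl)aristol-9-en-8-one | CC(=O)c1c(O)cc(OC)c(c1O)[C@H]1CC[C@@H](C)[C@]2(C)[C@H]3[C@H](C3(C)C)C(=O)C=C12
F4 | step 8 | 9,10-epoxy ketone of F3 (9α,10α-epoxide drawn) | CC(=O)c1c(O)cc(OC)c(c1O)[C@H]1CC[C@@H](C)[C@]2(C)[C@H]3[C@H](C3(C)C)C(=O)[C@H]3O[C@@]312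
F5 | step 9 | C10–O6' cyclised 9-hydroxy-8-ketone (ketol, C9 not defined) | CC(=O)c1c(O)cc(OC)c2c1O[C@]13C(O)C(=O)[C@@H]4[C@@H](C4(C)C)[C@@]1(C)[C@H](C)CC[C@H]23
F6 | step 10 | 8-hydroxy-9-ketone of 16 (C8 not defined) | CC(=O)c1c(O)cc(OC)c2c1O[C@]13C(=O)C(O)[C@@H]4[C@@H](C4(C)C)[C@@]1(C)[C@H](C)CC[C@H]23
F7 | step 10 | 8-O,2'-O-bis(tert-butyldimethylsilyl) ether of F6 | CC(=O)c1c(O[Si](C)(C)C(C)(C)C)cc(OC)c2c1O[C@]13C(=O)C(O[Si](C)(C)C(C)(C)C)[C@@H]4[C@@H](C4(C)C)[C@@]1(C)[C@H](C)CC[C@H]23
F8 | step 10 | 8-silyloxy-9-keto chalcone | COc1ccc(/C=C/C(=O)c2c(O)cc(OC)c3c2O[C@]24C(=O)C(O[Si](C)(C)C(C)(C)C)[C@@H]5[C@@H](C5(C)C)[C@@]2(C)[C@H](C)CC[C@H]34)cc1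
F9 | step 10 | 8-hydroxy-9-keto chalcone | COc1ccc(/C=C/C(=O)c2c(O)cc(OC)c3c2O[C@]24C(=O)C(O)[C@@H]5[C@@H](C5(C)C)[C@@]2(C)[C@H](C)CC[C@H]34)cc1
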